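Compounds 1–20 keep the same numbers throughout; the numbering follows the steps.

## Analysis of the target

Gericudranin E, compound 20, is a 2,3-dihydroflavonol: ring C is a chroman-4-one (O1, C2, C3, C4, C4a, C8a) fused to a phloroglucinol-type ring A that carries hydroxyls at C5 and C7 and a 4-hydroxybenzyl group at C6, and ring B is a 4-hydroxyphenyl group on C2. The only stereocentres are C2 and C3, both R, adjacent and trans, with aryl and hydroxyl both equatorial; this is the more stable relative arrangement, so the real stereochemical task is the absolute sense. The C3 hydrogen is α to the C4 ketone and O1 sits β to it on C2, so base can open ring C through the enolate and erase both centres. Oxidants carry the molecule on to the flavonol, and the methylene between two electron-rich rings and the free polyphenol are also easily oxidised. Two things make the synthesis hard: C6 and C8 both lie between two oxygens, so a late benzylation of ring A cannot tell them apart, and the α-hydroxy-β-aryloxy ketone must be made as one enantiomer and then handled without base. The strategy rests on the bonds O1–C2 and C3–C4 of ring C: cutting both leaves O1, C8a, C4a and C4 as an ortho-quinone methide of ring A, with C4 already oxygenated as the formyl carbon of a salicylaldehyde, and leaves C2–C3 as a styrene-type enol ester of ring B. Because that salicylaldehyde derives from a phenol with a mirror plane, the 6-benzyl regiochemistry is settled before ring C exists.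

## Retrosynthetic reasoning

**20 ⇒ 19 ⇒ 18 (no skeletal bond cut).** The four phenols of 20 are written as benzyl ethers (19), so that the last operation is a neutral hydrogenolysis, the kind of deprotection this base-sensitive ketol tolerates best. The C3 hydroxyl of 19 is traced to the acetate 18, because that oxygen enters the skeleton as part of an enol ester. The forward step must remove the ester under acid, never through the C3 enolate.

**18 ⇒ 17 ⇒ 16 (oxidation level of C4).** The ketone is taken back to the benzylic alcohol 17 and that to the methyl ether 16. This costs two functional-group steps, but C4 may then be any mixture of epimers. The forward chemistry is solvolysis of a benzylic ether activated by three ring A oxygens, then a non-basic alcohol oxidation; neither touches C2 or C3.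

**16 ⇒ 9 + 12 + 13 (O1–C2 and C3–C4).** Both bonds that join ring A to the C2–C3 unit are cut at once. Cutting here, rather than at C4–C4a or at the C2–aryl bond, turns ring A into salicylaldehyde 9, whose formyl carbon is C4 and whose phenol oxygen is O1. It turns C2–C3, with its aryl and oxygen substituents, into the (E)-enol acetate 12. Orthoformate 13 supplies the methoxy group that makes the aldehyde a cation precursor. The gain is ring C, two skeletal bonds and both stereocentres in one operation from achiral pieces. The forward reaction must form C3–C4 at the acetoxy-bearing alkene carbon, close O1–C2 trans, and do both on one enantioface under a chiral acid.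

**9 ⇒ 8 (C4–C4a).** Removing the formyl group leaves phenol 8, which has a mirror plane through its hydroxyl-bearing and benzyl-bearing carbons. The two ortho positions are identical and the para position is occupied, so an ortho-selective formylation can give only 9. This is where the 6- versus 8-benzyl question is answered.

**8 ⇒ 7 ⇒ 6 ⇒ 3 + 5 (diarylmethane C–C bond).** Allyl ether 7 is the protected form of 8. Its methylene is traced to carbinol 6, and the aryl–carbinol bond is cut to aldehyde 3 and Grignard reagent 5, made from bromide 4. The cut is placed at the former formyl carbon of 3 because this keeps the ring A piece symmetric throughout. Forward, an aryl Grignard addition and an ionic deoxygenation are needed, and both are favoured by the electron-rich rings.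

**3 ⇒ 2 ⇒ 1 (oxygen differentiation).** The three hydroxyls of 1 are told apart by their relation to the formyl group. The para hydroxyl is capped first with allyl (2), then the two chelated ortho hydroxyls with benzyl (3). Allyl is chosen because it survives base, Grignard reagent and acid and can later be removed with benzyl ethers present.

**12 ⇒ 11 ⇒ 10.** The enol acetate is the O-acetylated enol of arylacetaldehyde 11, which comes from oxidation of primary alcohol 10. No C–C bond has to be made for this fragment.

## Alternatives that were turned down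

Alternative 1: ring A built last by photochemical benzannulation.
- Disconnection: four bonds of ring A are cut (C8–C8a, C5–C6, C7–C8, C4a–C5). This leaves the enantiopure ring C diazoketone (2R,3R)-3-(benzyloxy)-2-[4-(benzyloxy)phenyl]-6-(diazoacetyl)-2,3-dihydro-4H-pyran-4-one A2 and the siloxyalkyne triisopropyl({3-[4-(benzyloxy)phenyl]prop-1-yn-1-yl}oxy)silane A3.
- Forward key step: irradiation of A2 triggers Wolff rearrangement to a vinylketene, which adds A3 in a [2+2] sense. The cyclobutenone opens, the dienylketene closes by six-electron electrocyclisation and tautomerises to the ring A phenol (2R,3R)-3-(benzyloxy)-6-[4-(benzyloxy)benzyl]-2-[4-(benzyloxy)phenyl]-5-hydroxy-7-(triisopropylsilyloxy)chroman-4-one A1, a protected form of 20 with the C5 hydroxyl free.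
- For it: the polarity of A3 alone fixes the 6-benzyl pattern, and the C5 and C7 oxygens of A1 emerge differentiated. Both stereocentres would come from established asymmetric chemistry before the key step. On stereochemical certainty this is stronger than an untested enantioselective cycloaddition.
- Against it: A2 is harder to make than anything in the chosen route. A 2-aryl-3-alkoxy-dihydropyranone with an acyl group at C6 needs its own multi-step asymmetric synthesis, and its C3 hydrogen is α to a vinylogous ester carbonyl. The cross-conjugated enone absorbs the light meant for the diazo group, which invites dimerisation and fragmentation. A3 carries a propargylic, benzylic methylene next to an ynol ether and should isomerise easily. Four bonds must form in sequence with the stereocentres already on board.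
- Comparison: the step count would clearly exceed that of the chosen route. The chosen route gives up pre-set stereochemistry and offers instead ring C from robust achiral partners, with the stereocentres created only when the ring forms.

Alternative 2: aryl ether first, ring C closed by Parham-type acylation.
- Disconnection: C4–C4a (aryllithium plus Weinreb amide) and O1–C2 (phenol plus epoxide).
- Forward: phenol 8 of the present route opens the glycidic ester methyl (2R,3S)-3-[4-(benzyloxy)phenyl]oxirane-2-carboxylate A6 at the benzylic carbon with inversion. Silylation, conversion of the ester into the Weinreb amide and ortho-bromination give the bromo amide (2R,3R)-3-{3,5-bis(benzyloxy)-4-[4-(benzyloxy)benzyl]-2-bromophenoxy}-3-[4-(benzyloxy)phenyl]-2-(tert-butyldimethylsilyloxy)-N-methoxy-N-methylpropanamide A5. Halogen–lithium exchange on A5 with an alkyllithium at low temperature and attack of the aryllithium on the amide close ring C to (2R,3R)-5,7-bis(benzyloxy)-6-[4-(benzyloxy)benzyl]-2-[4-(benzyloxy)phenyl]-3-(tert-butyldimethylsilyloxy)chroman-4-one A4.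
- For it: every step is of a known type. The stereocentres of A6 derive from a catalytic asymmetric oxidation of a cinnamate, and the symmetric phenol settles the regiochemistry just as here. On reliability of the stereochemistry it is stronger than the chosen route.
- Against it: opening of A6 at its 4-alkoxybenzylic carbon has SN1 character, which erodes the anti relationship, and the very electron-rich phenol can attack through carbon. The exchange step puts a strong base next to the four benzyl ethers of A5 and an amide whose α-hydrogen lies β to an aryloxide leaving group. The aryllithium is flanked on both sides.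
- Comparison: from 8 it needs about five steps to reach A4 and two more deprotections, where the chosen route needs one formylation and one ring-forming step. The chosen route avoids strongly basic steps but carries the risk of an unprecedented asymmetric induction.

Alternative 3: carbonylative three-component assembly of the flavone.
- Disconnection: C4a–C4, C4–C3 and O1–C2, with C4 supplied by carbon monoxide A10.
- Forward key step: the iodophenol 3,5-bis(benzyloxy)-4-[4-(benzyloxy)benzyl]-2-iodophenol A8, from iodination of phenol 8, is coupled under A10 with the alkyne 1-(benzyloxy)-4-ethynylbenzene A9 by a divalent palladium phosphine precatalyst and a secondary amine. The phenol adds 6-endo to the ynone to give the flavone 5,7-bis(benzyloxy)-6-[4-(benzyloxy)benzyl]-2-[4-(benzyloxy)phenyl]-4H-chromen-4-one A7.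
- For it: this is the most convergent and most dependable ring-forming step of the four strategies. All carbons of ring C arrive in one flask from A8, A9 and A10, and regiochemistry again comes from the symmetric phenol.
- Against it: A7 is flat. C2 and C3 must afterwards receive H and OH on the same face and enantioselectively. That means an asymmetric conjugate reduction of a hindered, electron-rich 5,7-dialkoxyflavone followed by enolate hydroxylation, and the enolate is exactly the species that expels O1 and opens ring C. An epoxidation path instead leads towards the flavonol oxidation level. 5-exo closure to the aurone also competes.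
- Comparison: it is stronger in the robustness of the ring closure. The chosen route installs oxygen at C3 and C4 and both stereocentres during ring formation, so nothing has to be corrected on a finished, fragile ring C.

Key step: step 9

Assumption: the sense of induction of the confined acid in step 9 cannot be derived beforehand, so the antipode that leads to (2R,3S)-16 is taken to be found by a short screen, with enantiomeric purity assayed on ketone 18, where C4 is no longer a stereocentre.
Remark: the C3 descriptor is S in 16 and 17 and R in 18, 19 and 20 with no change in space, because oxidation of C4 raises its CIP rank above that of C2.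
Assumption: alcohol 10 is taken as a purchased material.

## Route

Step 1
Reactants: 1 2,4,6-trihydroxybenzaldehyde
Product: 2 4-(allyloxy)-2,6-dihydroxybenzaldehyde
Conditions: allyl bromide (1.0 equiv), CsHCO3 (1.1 equiv), MeCN, 60 °C
Reagents that add atoms: allyl bromide, C=CCBr
Why: The 4-hydroxyl is para to the formyl group, the most acidic and the only one not held in a hydrogen bond to the carbonyl, so one equivalent of a weak base should form and alkylate mainly its phenoxide (regioselective Williamson etherification).

Step 2
Reactants: 2 4-(allyloxy)-2,6-dihydroxybenzaldehyde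
Product: 3 4-(allyloxy)-2,6-bis(benzyloxy)benzaldehyde
Conditions: BnBr (2.4 equiv), K2CO3, DMF, 60 °C
Reagents that add atoms: benzyl bromide, BrCc1ccccc1
Why: With excess base and halide in a dipolar aprotic solvent both chelated ortho hydroxyls are O-benzylated in turn (Williamson etherification); the allyl ether marks the oxygen that later becomes O1.

Step 3
Reactants: 3 4-(allyloxy)-2,6-bis(benzyloxy)benzaldehyde; 4 1-(benzyloxy)-4-bromobenzene
Product: 6 [4-(allyloxy)-2,6-bis(benzyloxy)phenyl][4-(benzyloxy)phenyl]methanol (racemic), via [4-(benzyloxy)phenyl]magnesium bromide 5 (not isolated)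
Conditions: 4, Mg turnings, THF, 50 °C; then 3, 0 °C to rt; aq. NH4Cl
Reagents that add atoms: none
Why: Aryl Grignard formation and 1,2-addition to a hindered but non-enolisable aldehyde (Grignard reaction); the carbinol centre is racemic and is removed in the next step.

Step 4
Reactants: 6 [4-(allyloxy)-2,6-bis(benzyloxy)phenyl][4-(benzyloxy)phenyl]methanol
Product: 7 5-(allyloxy)-1,3-bis(benzyloxy)-2-[4-(benzyloxy)benzyl]benzene
Conditions: Et3SiH (3 equiv), TFA (2 equiv), CH2Cl2, −20 to 0 °C
Reagents that add atoms: none
Why: The benzhydrol ionises readily to a cation stabilised by the trioxygenated ring and the 4-benzyloxyphenyl group, and the silane delivers hydride (ionic hydrogenation); allyl and benzyl ethers are inert under these mild conditions and excess silane outcompetes Friedel–Crafts capture.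

Step 5
Reactants: 7 5-(allyloxy)-1,3-bis(benzyloxy)-2-[4-(benzyloxy)benzyl]benzene
Product: 8 3,5-bis(benzyloxy)-4-[4-(benzyloxy)benzyl]phenol
Conditions: Pd(PPh3)4 (3 mol%), morpholine (5 equiv), THF, rt
Reagents that add atoms: none
Why: Zerovalent palladium ionises the aryl allyl ether to a π-allyl complex and the phenoxide, and morpholine takes up the allyl group (Tsuji–Trost deallylation); benzyl ethers are untouched.

Step 6
Reactants: 8 3,5-bis(benzyloxy)-4-[4-(benzyloxy)benzyl]phenol
Product: 9 2,4-bis(benzyloxy)-3-[4-(benzyloxy)benzyl]-6-hydroxybenzaldehyde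
Conditions: MgCl2, Et3N, (CH2O)n, MeCN, reflux; dilute aq. HCl work-up
Reagents that add atoms: paraformaldehyde (as formaldehyde), C=O
Why: The magnesium phenoxide delivers formaldehyde to the ortho carbon through a chelate and the resulting benzylic alkoxide is oxidised by a second equivalent of formaldehyde (Casnati–Skattebøl ortho-formylation); the two ortho positions are identical by symmetry and the para position is blocked, so one aldehyde is expected, and the chelated product is deactivated towards a second formylation.

Step 7
Reactants: 10 2-[4-(benzyloxy)phenyl]ethanol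
Product: 11 2-[4-(benzyloxy)phenyl]acetaldehyde
Conditions: Dess–Martin periodinane, CH2Cl2, 0 °C to rt
Reagents that add atoms: none
Why: Dess–Martin oxidation stops at the enolisable arylacetaldehyde under neutral anhydrous conditions; the crude aldehyde is used at once.

Step 8
Reactants: 11 2-[4-(benzyloxy)phenyl]acetaldehyde
Product: 12 (E)-2-[4-(benzyloxy)phenyl]ethenyl acetate
Conditions: Ac2O, KOAc, 120 °C; (E)-isomer separated by crystallisation or chromatography
Reagents that add atoms: acetic anhydride, CC(=O)OC(C)=O
Why: Acetate-mediated enolisation and O-acetylation of the aldehyde (enol acetylation); both geometric isomers are to be expected with the less hindered (E)-isomer predominating, and this isomer is purified for the key step.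

Step 9
Reactants: 9 2,4-bis(benzyloxy)-3-[4-(benzyloxy)benzyl]-6-hydroxybenzaldehyde; 12 (E)-2-[4-(benzyloxy)phenyl]ethenyl acetate; 13 trimethyl orthoformate
Product: 16 (2R,3S)-5,7-bis(benzyloxy)-6-[4-(benzyloxy)benzyl]-2-[4-(benzyloxy)phenyl]-4-methoxychroman-3-yl acetate (2,3-trans; C4 epimers), via dimethyl acetal 14 (not isolated), via O-methyl o-quinone methide cation 15 (not isolated)
Conditions: 9, 13 (1.1 equiv), one antipode of the confined acid HN[P(=NSO2CF3)(O,O'-1,1'-binaphthyl-2,2'-diyl)]2 bearing 3,5-(CF3)2C6H3 groups at the 3,3'-positions (5 mol%), CHCl3, rt until 14 has formed; then 12 (1.3 equiv), −40 to −20 °C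
Reagents that add atoms: none
Why: Proposed new method: the acid and 13 first convert 9 into acetal 14, which ionises to the 2-hydroxyaryl methoxycarbenium ion 15 (the O-methylated ortho-quinone methide), held as a contact ion pair in the chiral pocket with the phenolic OH hydrogen-bonded to the anion. The acetoxy-bearing alkene carbon of 12 attacks the methide carbon (C3–C4), because the 4-benzyloxyphenyl group stabilises positive charge far better than the acetoxy group and so places the charge at benzylic C2. The phenol oxygen then captures that cation (O1–C2), a six-membered closure that is 6-endo with respect to the cationic carbon and completes a polar, stepwise or strongly asynchronous oxa-[4+2]. The closest known reaction types are the achiral acid-catalysed condensation of salicylaldehydes, orthoformates and styrenes to 2-aryl-4-alkoxychromans, and chiral phosphoric or imidodiphosphoric acid-catalysed [4+2] reactions of ortho-quinone methides generated from salicylaldehydes or 2-hydroxybenzyl alcohols. C3 is set in the C–C bond-forming event by the face of the enol ester that the ion pair exposes, so the catalyst has to control both the cation face and the mutual orientation of the partners. C2 follows from C3, since the (E)-alkene and closure through a half-chair with aryl and acetoxy pseudo-equatorial give the 2,3-trans ring, and any acid-reversible opening at benzylic C2 can only funnel towards this more stable isomer. C4 is left uncontrolled because it is oxidised later; its epimers are harmless as long as both carry the same C3 configuration, as they do when they arise by methanol exchange at C4. The step also needs 12 to meet 15 and not the dimethoxycarbenium ion of 13 (secured by forming 14 with barely more than one equivalent of 13 before 12 is added), O-capture by the tethered phenol and not by the acetate carbonyl (secured by the unstrained six-membered closure), and no second alkylation of re-ionised product (limited excess of 12, liberated methanol left in the medium, low temperature).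

Step 10
Reactants: 16 (2R,3S)-5,7-bis(benzyloxy)-6-[4-(benzyloxy)benzyl]-2-[4-(benzyloxy)phenyl]-4-methoxychroman-3-yl acetate
Product: 17 (2R,3S)-5,7-bis(benzyloxy)-6-[4-(benzyloxy)benzyl]-2-[4-(benzyloxy)phenyl]-4-hydroxychroman-3-yl acetate (C4 epimers)
Conditions: p-TsOH·H2O (10 mol%), THF/H2O 4:1, 0.02 M, rt
Reagents that add atoms: water, O
Why: The C4 carbon is ortho and para to three ring A oxygens, so its ether ionises under mild acid (SN1 solvolysis of an activated benzylic ether); a cation this well stabilised should be trapped directly by the large excess of water without needing participation by the neighbouring acetate, and high dilution suppresses attack by C8 of a second molecule. C2 and C3 are not involved and both C4 epimers are carried on.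

Step 11
Reactants: 17 (2R,3S)-5,7-bis(benzyloxy)-6-[4-(benzyloxy)benzyl]-2-[4-(benzyloxy)phenyl]-4-hydroxychroman-3-yl acetate
Product: 18 (2R,3R)-5,7-bis(benzyloxy)-6-[4-(benzyloxy)benzyl]-2-[4-(benzyloxy)phenyl]-4-oxochroman-3-yl acetate
Conditions: Dess–Martin periodinane, CH2Cl2, 0 °C to rt
Reagents that add atoms: none
Why: Dess–Martin oxidation of the secondary benzylic alcohol under non-basic conditions; both C4 epimers converge on one ketone, the diarylmethane CH2 is not attacked by this reagent, and C2 and C3 keep their configuration.

Step 12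
Reactants: 18 (2R,3R)-5,7-bis(benzyloxy)-6-[4-(benzyloxy)benzyl]-2-[4-(benzyloxy)phenyl]-4-oxochroman-3-yl acetate
Product: 19 (2R,3R)-5,7-bis(benzyloxy)-6-[4-(benzyloxy)benzyl]-2-[4-(benzyloxy)phenyl]-3-hydroxychroman-4-one
Conditions: HCl (1.25 M in MeOH), THF, rt to 40 °C
Reagents that add atoms: none
Why: Acid-catalysed transesterification removes the acetate without forming the C3 enolate, so ring C cannot open by β-elimination of the aryloxide; benzyl ethers tolerate dilute methanolic HCl, and any that were lost would be removed in the next step anyway.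

Step 13
Reactants: 19 (2R,3R)-5,7-bis(benzyloxy)-6-[4-(benzyloxy)benzyl]-2-[4-(benzyloxy)phenyl]-3-hydroxychroman-4-one
Product: 20 gericudranin E, (2R,3R)-3,5,7-trihydroxy-6-(4-hydroxybenzyl)-2-(4-hydroxyphenyl)chroman-4-one
Conditions: H2 (1 atm), Pd/C (10% palladium on carbon), EtOAc/MeOH, rt
Reagents that add atoms: none
Why: Hydrogenolysis of the four benzyl ethers under neutral conditions; the aryl ketone, the diarylmethane and the benzylic C2–O1 bond should survive at atmospheric pressure if the reaction is stopped after uptake of four equivalents, and no stereocentre is touched.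

## Compound list

1 | 2,4,6-trihydroxybenzaldehyde | O=Cc1c(O)cc(O)cc1O | starting material
2 | 4-(allyloxy)-2,6-dihydroxybenzaldehyde | O=Cc1c(O)cc(OCC=C)cc1O | intermediate
3 | 4-(allyloxy)-2,6-bis(benzyloxy)benzaldehyde | O=Cc1c(OCc2ccccc2)cc(OCC=C)cc1OCc1ccccc1 | intermediate
4 | 1-(benzyloxy)-4-bromobenzene | Brc1ccc(OCc2ccccc2)cc1 | starting material
5 | [4-(benzyloxy)phenyl]magnesium bromide (not isolated) | Br[Mg]c1ccc(OCc2ccccc2)cc1 | intermediate
6 | [4-(allyloxy)-2,6-bis(benzyloxy)phenyl][4-(benzyloxy)phenyl]methanol (racemic) | OC(c1ccc(OCc2ccccc2)cc1)c1c(OCc2ccccc2)cc(OCC=C)cc1OCc1ccccc1 | intermediate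
7 | 5-(allyloxy)-1,3-bis(benzyloxy)-2-[4-(benzyloxy)benzyl]benzene | C=CCOc1cc(OCc2ccccc2)c(Cc2ccc(OCc3ccccc3)cc2)c(OCc2ccccc2)c1 | intermediate
8 | 3,5-bis(benzyloxy)-4-[4-(benzyloxy)benzyl]phenol | Oc1cc(OCc2ccccc2)c(Cc2ccc(OCc3ccccc3)cc2)c(OCc2ccccc2)c1 | intermediate
9 | 2,4-bis(benzyloxy)-3-[4-(benzyloxy)benzyl]-6-hydroxybenzaldehyde | O=Cc1c(O)cc(OCc2ccccc2)c(Cc2ccc(OCc3ccccc3)cc2)c1OCc1ccccc1 | intermediate
10 | 2-[4-(benzyloxy)phenyl]ethanol | OCCc1ccc(OCc2ccccc2)cc1 | starting material
11 | 2-[4-(benzyloxy)phenyl]acetaldehyde | O=CCc1ccc(OCc2ccccc2)cc1 | intermediate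
12 | (E)-2-[4-(benzyloxy)phenyl]ethenyl acetate | CC(=O)O/C=C/c1ccc(OCc2ccccc2)cc1 | intermediate
13 | trimethyl orthoformate | COC(OC)OC | starting material
14 | 3,5-bis(benzyloxy)-4-[4-(benzyloxy)benzyl]-2-(dimethoxymethyl)phenol (not isolated) | COC(OC)c1c(O)cc(OCc2ccccc2)c(Cc2ccc(OCc3ccccc3)cc2)c1OCc1ccccc1 | intermediate
15 | {2,4-bis(benzyloxy)-3-[4-(benzyloxy)benzyl]-6-hydroxyphenyl}methylidene(methyl)oxonium, the O-methyl o-quinone methide cation (not isolated) | C[O+]=Cc1c(O)cc(OCc2ccccc2)c(Cc2ccc(OCc3ccccc3)cc2)c1OCc1ccccc1 | intermediate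
16 | (2R,3S)-5,7-bis(benzyloxy)-6-[4-(benzyloxy)benzyl]-2-[4-(benzyloxy)phenyl]-4-methoxychroman-3-yl acetate (C4 epimers) | COC1c2c(cc(OCc3ccccc3)c(Cc3ccc(OCc4ccccc4)cc3)c2OCc2ccccc2)O[C@H](c2ccc(OCc3ccccc3)cc2)[C@H]1OC(C)=O | intermediate
17 | (2R,3S)-5,7-bis(benzyloxy)-6-[4-(benzyloxy)benzyl]-2-[4-(benzyloxy)phenyl]-4-hydroxychroman-3-yl acetate (C4 epimers) | OC1c2c(cc(OCc3ccccc3)c(Cc3ccc(OCc4ccccc4)cc3)c2OCc2ccccc2)O[C@H](c2ccc(OCc3ccccc3)cc2)[C@H]1OC(C)=O | intermediate
18 | (2R,3R)-5,7-bis(benzyloxy)-6-[4-(benzyloxy)benzyl]-2-[4-(benzyloxy)phenyl]-4-oxochroman-3-yl acetate | O=C1c2c(cc(OCc3ccccc3)c(Cc3ccc(OCc4ccccc4)cc3)c2OCc2ccccc2)O[C@H](c2ccc(OCc3ccccc3)cc2)[C@H]1OC(C)=O | intermediate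
19 | (2R,3R)-5,7-bis(benzyloxy)-6-[4-(benzyloxy)benzyl]-2-[4-(benzyloxy)phenyl]-3-hydroxychroman-4-one | O=C1c2c(cc(OCc3ccccc3)c(Cc3ccc(OCc4ccccc4)cc3)c2OCc2ccccc2)O[C@H](c2ccc(OCc3ccccc3)cc2)[C@H]1O | intermediate
20 | gericudranin E, (2R,3R)-3,5,7-trihydroxy-6-(4-hydroxybenzyl)-2-(4-hydroxyphenyl)chroman-4-one | O=C1c2c(cc(O)c(Cc3ccc(O)cc3)c2O)O[C@H](c2ccc(O)cc2)[C@H]1O | target

## Step count and least certain steps

Total step count: 13. Longest linear sequence: 11 steps (steps 1–6 and 9–13, from 1 to 20); the enol acetate branch contributes steps 7 and 8.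

**Step 9 (key step).** What may go wrong: the enol acetate faces may be poorly discriminated, because the catalyst must govern the cation face and the endo/exo orientation at once. C–C bond formation may be slow, since cation 15 is stabilised by three oxygens, which gives time for acid-catalysed addition of methanol to 12 or for alkylation of 12 by residual orthoformate-derived cation. The product may re-ionise at C4 and be alkylated a second time by 12. Fallback (known chemistry), from 9 to 19: the phenol of 9 is capped with MOMCl and iPr2NEt to give 2,4-bis(benzyloxy)-3-[4-(benzyloxy)benzyl]-6-(methoxymethoxy)benzaldehyde F1. MeMgBr adds to F1 to give 1-{2,4-bis(benzyloxy)-3-[4-(benzyloxy)benzyl]-6-(methoxymethoxy)phenyl}ethanol F2, and Dess–Martin oxidation gives 1-{2,4-bis(benzyloxy)-3-[4-(benzyloxy)benzyl]-6-(methoxymethoxy)phenyl}ethanone F3. Claisen–Schmidt condensation of F3 with purchased 4-(benzyloxy)benzaldehyde F4 (KOH, EtOH) gives the chalcone (E)-1-{2,4-bis(benzyloxy)-3-[4-(benzyloxy)benzyl]-6-(methoxymethoxy)phenyl}-3-[4-(benzyloxy)phenyl]prop-2-en-1-one F5. Juliá–Colonna epoxidation of F5 (poly-L-leucine, urea–H2O2, DBU, THF) is expected to give {2,4-bis(benzyloxy)-3-[4-(benzyloxy)benzyl]-6-(methoxymethoxy)phenyl}{(2R,3S)-3-[4-(benzyloxy)phenyl]oxiran-2-yl}methanone F6. Methanolic HCl then removes the MOM group of F6, and the freed phenol opens the epoxide at the benzylic carbon with inversion to the 2,3-trans ketol, so the route is rejoined at 19.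

**Step 10.** What may go wrong: the acetyl group may migrate from O3 to O4 through the neighbouring acetoxonium/ortho-acid pathway, so that the wrong hydroxyl is oxidised next. The C4 cation may also be captured by C8 of a second molecule (flavan dimerisation) or lose the C3 hydrogen. Fallback, from 16 to 20, which replaces the migrating ester by an ether: K2CO3/MeOH on the base-stable flavan 16 gives (2R,3S)-5,7-bis(benzyloxy)-6-[4-(benzyloxy)benzyl]-2-[4-(benzyloxy)phenyl]-4-methoxychroman-3-ol F7. NaH and BnBr convert F7 into (2R,3S)-3,5,7-tris(benzyloxy)-6-[4-(benzyloxy)benzyl]-2-[4-(benzyloxy)phenyl]-4-methoxychroman F8. Dilute aqueous acid under high dilution gives (2R,3S)-3,5,7-tris(benzyloxy)-6-[4-(benzyloxy)benzyl]-2-[4-(benzyloxy)phenyl]chroman-4-ol F9, and Dess–Martin oxidation gives (2R,3R)-3,5,7-tris(benzyloxy)-6-[4-(benzyloxy)benzyl]-2-[4-(benzyloxy)phenyl]chroman-4-one F10. Hydrogenolysis of F10 over Pd/C removes all five benzyl groups and arrives directly at 20.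

**Step 12.** What may go wrong: acidolysis of the hindered α-acyloxy ketone may be sluggish. Forcing it invites enolisation at C3 (formation of the cis epimer) and partial loss of benzyl ethers, giving mixtures that are hard to follow. Fallback, from 18 to 20: hydrogenolysis is run first (H2, Pd/C) to give (2R,3R)-5,7-dihydroxy-6-(4-hydroxybenzyl)-2-(4-hydroxyphenyl)-4-oxochroman-3-yl acetate F11. The acetate of F11 is then removed with methanolic HCl on the free polyphenol, where the chelated 5-hydroxyl lowers the tendency of the ketone to enolise and no benzyl ether remains to be lost, and 20 is reached.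

**Step 1.** What may go wrong: over-alkylation at an ortho hydroxyl and C-allylation of the phloroglucinol ring, which erode the mono-4-O selectivity on which the symmetry of 8 depends. Fallback, from 4 (through its Grignard reagent 5) to 8, with the future phenol oxygen masked as bromine: purchased 4-bromo-2,6-difluorobenzaldehyde F12 undergoes double SNAr with BnOH/KOtBu in THF to give 2,6-bis(benzyloxy)-4-bromobenzaldehyde F13. Reagent 5 adds to F13 to give [2,6-bis(benzyloxy)-4-bromophenyl][4-(benzyloxy)phenyl]methanol F14, and Et3SiH/TFA gives 1,3-bis(benzyloxy)-2-[4-(benzyloxy)benzyl]-5-bromobenzene F15. Palladium-catalysed hydroxylation of F15 (Pd2(dba)3, tBuXPhos, KOH, dioxane/H2O, 100 °C) converts the bromide into phenol 8.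

## Further compounds

F1 | step 9 | 2,4-bis(benzyloxy)-3-[4-(benzyloxy)benzyl]-6-(methoxymethoxy)benzaldehyde | O=Cc1c(OCOC)cc(OCc2ccccc2)c(Cc2ccc(OCc3ccccc3)cc2)c1OCc1ccccc1
F2 | step 9 | 1-{2,4-bis(benzyloxy)-3-[4-(benzyloxy)benzyl]-6-(methoxymethoxy)phenyl}ethanol (racemic) | CC(O)c1c(OCOC)cc(OCc2ccccc2)c(Cc2ccc(OCc3ccccc3)cc2)c1OCc1ccccc1
F3 | step 9 | 1-{2,4-bis(benzyloxy)-3-[4-(benzyloxy)benzyl]-6-(methoxymethoxy)phenyl}ethanone | CC(=O)c1c(OCOC)cc(OCc2ccccc2)c(Cc2ccc(OCc3ccccc3)cc2)c1OCc1ccccc1
F4 | step 9 | 4-(benzyloxy)benzaldehyde (purchased) | O=Cc1ccc(OCc2ccccc2)cc1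
F5 | step 9 | (E)-1-{2,4-bis(benzyloxy)-3-[4-(benzyloxy)benzyl]-6-(methoxymethoxy)phenyl}-3-[4-(benzyloxy)phenyl]prop-2-en-1-one | O=C(/C=C/c1ccc(OCc2ccccc2)cc1)c1c(OCOC)cc(OCc2ccccc2)c(Cc2ccc(OCc3ccccc3)cc2)c1OCc1ccccc1
F6 | step 9 | {2,4-bis(benzyloxy)-3-[4-(benzyloxy)benzyl]-6-(methoxymethoxy)phenyl}{(2R,3S)-3-[4-(benzyloxy)phenyl]oxiran-2-yl}methanone | O=C([C@@H]1O[C@H]1c1ccc(OCc2ccccc2)cc1)c1c(OCOC)cc(OCc2ccccc2)c(Cc2ccc(OCc3ccccc3)cc2)c1OCc1ccccc1
F7 | step 10 | (2R,3S)-5,7-bis(benzyloxy)-6-[4-(benzyloxy)benzyl]-2-[4-(benzyloxy)phenyl]-4-methoxychroman-3-ol (C4 epimers) | COC1c2c(cc(OCc3ccccc3)c(Cc3ccc(OCc4ccccc4)cc3)c2OCc2ccccc2)O[C@H](c2ccc(OCc3ccccc3)cc2)[C@H]1O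
F8 | step 10 | (2R,3S)-3,5,7-tris(benzyloxy)-6-[4-(benzyloxy)benzyl]-2-[4-(benzyloxy)phenyl]-4-methoxychroman (C4 epimers) | COC1c2c(cc(OCc3ccccc3)c(Cc3ccc(OCc4ccccc4)cc3)c2OCc2ccccc2)O[C@H](c2ccc(OCc3ccccc3)cc2)[C@H]1OCc1ccccc1
F9 | step 10 | (2R,3S)-3,5,7-tris(benzyloxy)-6-[4-(benzyloxy)benzyl]-2-[4-(benzyloxy)phenyl]chroman-4-ol (C4 epimers) | OC1c2c(cc(OCc3ccccc3)c(Cc3ccc(OCc4ccccc4)cc3)c2OCc2ccccc2)O[C@H](c2ccc(OCc3ccccc3)cc2)[C@H]1OCc1ccccc1
F10 | step 10 | (2R,3R)-3,5,7-tris(benzyloxy)-6-[4-(benzyloxy)benzyl]-2-[4-(benzyloxy)phenyl]chroman-4-one | O=C1c2c(cc(OCc3ccccc3)c(Cc3ccc(OCc4ccccc4)cc3)c2OCc2ccccc2)O[C@H](c2ccc(OCc3ccccc3)cc2)[C@H]1OCc1ccccc1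
F11 | step 12 | (2R,3R)-5,7-dihydroxy-6-(4-hydroxybenzyl)-2-(4-hydroxyphenyl)-4-oxochroman-3-yl acetate | O=C1c2c(cc(O)c(Cc3ccc(O)cc3)c2O)O[C@H](c2ccc(O)cc2)[C@H]1OC(C)=O
F12 | step 1 | 4-bromo-2,6-difluorobenzaldehyde (purchased) | O=Cc1c(F)cc(Br)cc1F
F13 | step 1 | 2,6-bis(benzyloxy)-4-bromobenzaldehyde | O=Cc1c(OCc2ccccc2)cc(Br)cc1OCc1ccccc1
F14 | step 1 | [2,6-bis(benzyloxy)-4-bromophenyl][4-(benzyloxy)phenyl]methanol (racemic) | OC(c1ccc(OCc2ccccc2)cc1)c1c(OCc2ccccc2)cc(Br)cc1OCc1ccccc1
F15 | step 1 | 1,3-bis(benzyloxy)-2-[4-(benzyloxy)benzyl]-5-bromobenzene | Brc1cc(OCc2ccccc2)c(Cc2ccc(OCc3ccccc3)cc2)c(OCc2ccccc2)c1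
A1 | alternative 1 | (2R,3R)-3-(benzyloxy)-6-[4-(benzyloxy)benzyl]-2-[4-(benzyloxy)phenyl]-5-hydroxy-7-(triisopropylsilyloxy)chroman-4-one | O=C1c2c(cc(O[Si](C(C)C)(C(C)C)C(C)C)c(Cc3ccc(OCc4ccccc4)cc3)c2O)O[C@H](c2ccc(OCc3ccccc3)cc2)[C@H]1OCc1ccccc1
A2 | alternative 1 | (2R,3R)-3-(benzyloxy)-2-[4-(benzyloxy)phenyl]-6-(diazoacetyl)-2,3-dihydro-4H-pyran-4-one | O=C1C=C(C(=O)C=[N+]=[N-])O[C@H](c2ccc(OCc3ccccc3)cc2)[C@H]1OCc1ccccc1
A3 | alternative 1 | triisopropyl({3-[4-(benzyloxy)phenyl]prop-1-yn-1-yl}oxy)silane | CC(C)[Si](OC#CCc1ccc(OCc2ccccc2)cc1)(C(C)C)C(C)C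
A4 | alternative 2 | (2R,3R)-5,7-bis(benzyloxy)-6-[4-(benzyloxy)benzyl]-2-[4-(benzyloxy)phenyl]-3-(tert-butyldimethylsilyloxy)chroman-4-one | O=C1c2c(cc(OCc3ccccc3)c(Cc3ccc(OCc4ccccc4)cc3)c2OCc2ccccc2)O[C@H](c2ccc(OCc3ccccc3)cc2)[C@H]1O[Si](C)(C)C(C)(C)C
A5 | alternative 2 | (2R,3R)-3-{3,5-bis(benzyloxy)-4-[4-(benzyloxy)benzyl]-2-bromophenoxy}-3-[4-(benzyloxy)phenyl]-2-(tert-butyldimethylsilyloxy)-N-methoxy-N-methylpropanamide | CON(C)C(=O)[C@H](O[Si](C)(C)C(C)(C)C)[C@H](Oc1cc(OCc2ccccc2)c(Cc2ccc(OCc3ccccc3)cc2)c(OCc2ccccc2)c1Br)c1ccc(OCc2ccccc2)cc1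
A6 | alternative 2 | methyl (2R,3S)-3-[4-(benzyloxy)phenyl]oxirane-2-carboxylate | COC(=O)[C@@H]1O[C@H]1c1ccc(OCc2ccccc2)cc1
A7 | alternative 3 | 5,7-bis(benzyloxy)-6-[4-(benzyloxy)benzyl]-2-[4-(benzyloxy)phenyl]-4H-chromen-4-one | O=c1cc(-c2ccc(OCc3ccccc3)cc2)oc2cc(OCc3ccccc3)c(Cc3ccc(OCc4ccccc4)cc3)c(OCc3ccccc3)c12
A8 | alternative 3 | 3,5-bis(benzyloxy)-4-[4-(benzyloxy)benzyl]-2-iodophenol | Oc1cc(OCc2ccccc2)c(Cc2ccc(OCc3ccccc3)cc2)c(OCc2ccccc2)c1I
A9 | alternative 3 | 1-(benzyloxy)-4-ethynylbenzene | C#Cc1ccc(OCc2ccccc2)cc1
A10 | alternative 3 | carbon monoxide | [C-]#[O+]
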